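**Plan**

Labels: ring A = terminal guaiacyl ring, ring B = central syringyl ring, ring C = syringyl ring on C2 of the dihydrobenzofuran, ring D = its benzo ring; C7/C8/C9 = carbinol, aryloxy-bearing and hydroxymethyl carbons of each glycerol chain.
Cuts, in order: the ring D aryl–vinyl bond of the enal (Heck); C7–C8 and phenol O–C8 of the ring A chain, then of the ring B chain (aryloxyacetyl imide anti-aldol, the imide carbonyl becoming C9); last the C3–C3a bond of the dihydrobenzofuran.
Enabling feature: C3 of the dihydrobenzofuran holds both ring D carbon C3a and an exocyclic one-carbon oxygenated branch, which is what remains when the ring D carbon of a flavanone moves from the carbonyl carbon C4 to C3 and C4 is pushed out of the ring as an ester.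
Forward: chromone (ring D) → rhodium-catalysed aryl addition (ring C) → six-to-five ring contraction (furan ring) → two rounds of phenol alkylation, anti-aldol and reduction (ring B chain, then ring A chain) → Heck → desilylation.
Stereochemistry: C2 from the chiral diene on rhodium; C3 relayed from C2 in the ring contraction (trans); both (7R,8S) erythro pairs from the (S)-4-benzyloxazolidinone auxiliary in the magnesium anti-aldol.

Key step: step 6

Assumption: the (R,R)-diene is taken to deliver the aryl group to the chromone face that gives the (2R)-flavanone (as it gives (R)-3-arylcyclohexanones), and the (S)-imides are taken to react through the chelated Z-enolate in the magnesium aldol; if either sense proves opposite, the enantiomeric ligand or auxiliary is used.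

**Route**

Step 1
Reactants: 1 2'-hydroxy-3'-methoxyacetophenone
Product: 2 5'-bromo-2'-hydroxy-3'-methoxyacetophenone
Conditions: NBS, MeCN, 0 °C → rt
Reagents that add atoms: N-bromosuccinimide, O=C1CCC(=O)N1Br
Why: Electrophilic aromatic bromination; the free phenol directs para, a position also meta to the acetyl group, so C5' alone should be attacked.

Step 2
Reactants: 2 5'-bromo-2'-hydroxy-3'-methoxyacetophenone
Product: 4 6-bromo-8-methoxy-4H-chromen-4-one, via enaminone 3 (not isolated)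
Conditions: Me2NCH(OMe)2, toluene, 100 °C; then conc. HCl, CH2Cl2, 40 °C
Reagents that add atoms: N,N-dimethylformamide dimethyl acetal, COC(OC)N(C)C
Why: Enaminone condensation of the methyl ketone followed by acid-promoted addition of the phenol and loss of dimethylamine is the standard chromone synthesis from 2'-hydroxyacetophenones.

Step 3
Reactants: 5 4-bromo-2,6-dimethoxyphenol
Product: 6 2-(benzyloxy)-5-bromo-1,3-dimethoxybenzene
Conditions: BnBr, K2CO3, DMF, rt
Reagents that add atoms: benzyl bromide, BrCc1ccccc1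
Why: Williamson ether synthesis; the benzyl ether should withstand n-BuLi, aqueous base and the strongly acidic orthoformate medium of step 6.

Step 4
Reactants: 6 2-(benzyloxy)-5-bromo-1,3-dimethoxybenzene
Product: 9 (4-benzyloxy-3,5-dimethoxyphenyl)boronic acid, via aryllithium 7 (not isolated), via lithium triisopropoxyborate 8 (not isolated)
Conditions: n-BuLi, THF, −78 °C; B(Oi-Pr)3, −78 °C → rt; 1 M HCl
Reagents that add atoms: triisopropyl borate, CC(C)OB(OC(C)C)OC(C)C; water, O
Why: Bromine–lithium exchange at −78 °C outruns deprotonation, and borate trapping with hydrolysis is the standard arylboronic acid synthesis.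

Step 5
Reactants: 4 6-bromo-8-methoxy-4H-chromen-4-one; 9 (4-benzyloxy-3,5-dimethoxyphenyl)boronic acid
Product: 10 (2R)-2-(4-benzyloxy-3,5-dimethoxyphenyl)-6-bromo-8-methoxychroman-4-one
Conditions: 9 (3 equiv), [RhCl(C2H4)2]2 (3 mol %), (R,R)-Ph-bod* [(1R,4R)-2,5-diphenylbicyclo[2.2.2]octa-2,5-diene, 6.6 mol %], KOH (0.5 equiv), 1,4-dioxane/H2O 10:1, 40 °C
Reagents that add atoms: none
Why: Hayashi–Miyaura asymmetric 1,4-addition of an arylboronic acid to a chromone; the chiral diene on monovalent rhodium selects the enone face in the aryl-insertion step and so sets C2 as R, while the aryl bromide is inert to monovalent rhodium.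

Step 6
Reactants: 10 (2R)-2-(4-benzyloxy-3,5-dimethoxyphenyl)-6-bromo-8-methoxychroman-4-one
Product: 13 methyl (2R,3R)-2-(4-benzyloxy-3,5-dimethoxyphenyl)-5-bromo-7-methoxy-2,3-dihydrobenzofuran-3-carboxylate, via methyl enol ether 11 (not isolated), via trans-iodanyl ketal 12 (not isolated)
Conditions: PhI(OAc)2 (1.2 equiv), HC(OMe)3 (solvent), conc. H2SO4 (2 equiv), 0 °C → rt
Reagents that add atoms: trimethyl orthoformate, COC(OC)OC
Why: Acid and orthoformate should convert the ketone into enol ether 11, PhI(OAc)2 (trivalent iodine) then attacks C3 anti to the equatorial C2 aryl group and methanol re-adds at C4 to give ketal 12, whose ring D carbon C4a shifts from C4 to C3 as iodobenzene leaves, the dimethoxycarbenium ion at the old C4 collapsing to the methyl ester. The closest known reaction type is the oxidative ring contraction of flavanones to methyl 2-aryl-2,3-dihydrobenzofuran-3-carboxylates with hypervalent iodine or Tl(NO3)3 (trivalent thallium) in trimethyl orthoformate. The furan ring is closed by this 1,2-aryl shift through a bridged aryl transition state, a six-to-five ring contraction that forms the C3–C3a bond. C2 is untouched and controls C3: the iodane enters trans to the aryl group, migration inverts C3 and leaves the ester trans, which is also the epimer favoured under the acidic conditions. The step needs migration of C4a to beat dehydrogenation to the flavone and shift of the C2 aryl group; the C4–C4a bond antiperiplanar to the equatorial C3–I bond, the ring oxygen ortho to C4a and the two methoxy groups that stabilise the cation at C4 should secure this.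

Step 7
Reactants: 13 methyl (2R,3R)-2-(4-benzyloxy-3,5-dimethoxyphenyl)-5-bromo-7-methoxy-2,3-dihydrobenzofuran-3-carboxylate
Product: 14 methyl (2R,3R)-5-bromo-2-(4-hydroxy-3,5-dimethoxyphenyl)-7-methoxy-2,3-dihydrobenzofuran-3-carboxylate
Conditions: BCl3 (2.5 equiv), C6HMe5 (3 equiv), CH2Cl2, −78 °C; MeOH quench
Reagents that add atoms: none
Why: Lewis-acid debenzylation of an aryl benzyl ether with pentamethylbenzene as non-basic benzyl-cation scavenger; at −78 °C the methyl ethers, the ester and the aryl bromide (which hydrogenolysis would endanger) should be left alone.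

Step 8
Reactants: 15 (S)-4-benzyloxazolidin-2-one
Product: 17 (S)-4-benzyl-3-(2-bromoacetyl)oxazolidin-2-one, via lithium oxazolidinide 16 (not isolated)
Conditions: n-BuLi, THF, −78 °C; BrCH2COBr, −78 → 0 °C
Reagents that add atoms: bromoacetyl bromide, BrCC(Br)=O
Why: N-Acylation of the lithiated oxazolidinone (standard imide preparation); the acyl bromide reacts far faster than the alkyl bromide.

Step 9
Reactants: 14 methyl (2R,3R)-5-bromo-2-(4-hydroxy-3,5-dimethoxyphenyl)-7-methoxy-2,3-dihydrobenzofuran-3-carboxylate; 17 (S)-4-benzyl-3-(2-bromoacetyl)oxazolidin-2-one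
Product: 18 methyl (2R,3R)-2-{4-[2-((S)-4-benzyl-2-oxooxazolidin-3-yl)-2-oxoethoxy]-3,5-dimethoxyphenyl}-5-bromo-7-methoxy-2,3-dihydrobenzofuran-3-carboxylate
Conditions: K2CO3, acetone, 0 °C → rt
Reagents that add atoms: none
Why: Williamson O-alkylation; SN2 at the α-bromo imide should be much faster than attack of the hindered phenoxide on a carbonyl group, and the C3 ester proton is not touched by carbonate.

Step 10
Reactants: 19 syringaldehyde
Product: 20 4-formyl-2,6-dimethoxyphenyl acetate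
Conditions: Ac2O, pyridine, DMAP (cat.), CH2Cl2, rt
Reagents that add atoms: acetic anhydride, CC(=O)OC(C)=O
Why: Phenol acetylation; the acetate makes the aldehyde more electrophilic and is removed by LiBH4 in step 12 together with the auxiliary.

Step 11
Reactants: 18 ring C aryloxyacetyl imide; 20 4-formyl-2,6-dimethoxyphenyl acetate
Product: 22 (2R,3R)-anti-aldol adduct [3-(4-acetoxy-3,5-dimethoxyphenyl)-3-hydroxy-2-(ring C aryloxy)propanoyl imide of (S)-4-benzyloxazolidin-2-one; C3 methyl ester retained], via trimethylsilyl ether 21 (not isolated)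
Conditions: MgCl2 (0.2 equiv), Et3N (2 equiv), Me3SiCl (1.5 equiv), EtOAc, rt; then 0.5 M HCl, THF, 0 °C
Reagents that add atoms: none
Why: Evans-type magnesium halide-catalysed direct anti-aldol of a chiral N-acyloxazolidinone with a non-enolisable aromatic aldehyde; the chelated Z-enolate should react through a boat transition state on the face opposite the benzyl group, setting C8 (2R of the adduct) and anti C7 (3R), with silylation of the aldolate turning magnesium over.

Step 12
Reactants: 22 (2R,3R)-anti-aldol adduct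
Product: 23 (1R,2S)-2-{4-[(2R,3S)-5-bromo-3-(hydroxymethyl)-7-methoxy-2,3-dihydrobenzofuran-2-yl]-2,6-dimethoxyphenoxy}-1-(4-hydroxy-3,5-dimethoxyphenyl)propane-1,3-diol
Conditions: LiBH4 (6 equiv), MeOH (6 equiv), THF, 0 °C → rt; aq. NH4Cl
Reagents that add atoms: none
Why: Hydride reduction; LiBH4 should cleave the imide reductively to C9H2OH, reduce the C3 methyl ester to the hydroxymethyl group and cleave the aryl acetate in one operation without touching a stereocentre or the aryl bromide.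

Step 13
Reactants: 23 ring B phenol triol; 17 (S)-4-benzyl-3-(2-bromoacetyl)oxazolidin-2-one
Product: 24 (S)-4-benzyl-3-{2-[4-((1R,2S)-2-{4-[(2R,3S)-5-bromo-3-(hydroxymethyl)-7-methoxy-2,3-dihydrobenzofuran-2-yl]-2,6-dimethoxyphenoxy}-1,3-dihydroxypropyl)-2,6-dimethoxyphenoxy]acetyl}oxazolidin-2-one
Conditions: K2CO3, DMF, 0 °C → rt
Reagents that add atoms: none
Why: Chemoselective Williamson O-alkylation; carbonate ionises only the phenol, whose anion outcompetes the three neutral alcohols.

Step 14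
Reactants: 24 ring B aryloxyacetyl imide triol
Product: 25 tris(tert-butyldimethylsilyl) ether of 24 (silylated at the C3 hydroxymethyl group and at O7 and O9 of the ring B chain)
Conditions: t-BuMe2SiOTf (3.6 equiv), 2,6-lutidine (6 equiv), CH2Cl2, −78 → 0 °C
Reagents that add atoms: tert-butyldimethylsilyl trifluoromethanesulfonate, CC(C)(C)[Si](C)(C)OS(=O)(=O)C(F)(F)F
Why: Silyl ether formation; masking the three hydroxyl groups keeps them from binding magnesium or consuming Me3SiCl in step 16 and leaves one fluoride step for their release.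

Step 15
Reactants: 26 vanillin
Product: 27 4-formyl-2-methoxyphenyl acetate
Conditions: Ac2O, pyridine, DMAP (cat.), CH2Cl2, rt
Reagents that add atoms: acetic anhydride, CC(=O)OC(C)=O
Why: Phenol acetylation, for the same reasons as in step 10.

Step 16
Reactants: 25 tris-silyl imide; 27 4-formyl-2-methoxyphenyl acetate
Product: 29 (2R,3R)-anti-aldol adduct [3-(4-acetoxy-3-methoxyphenyl)-3-hydroxy-2-(ring B aryloxy)propanoyl imide of (S)-4-benzyloxazolidin-2-one; three silyl ethers retained], via trimethylsilyl ether 28 (not isolated)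
Conditions: MgCl2 (0.2 equiv), Et3N (2 equiv), Me3SiCl (1.5 equiv), EtOAc, rt; then 0.5 M HCl, THF, 0 °C
Reagents that add atoms: none
Why: Second Evans-type magnesium halide-catalysed anti-aldol; the same chelated Z-enolate model sets C8 and C7 of the ring A chain, and brief cold dilute acid should remove only the trimethylsilyl ether.

Step 17
Reactants: 29 (2R,3R)-anti-aldol adduct
Product: 30 (1R,2S)-1-(4-hydroxy-3-methoxyphenyl)-2-(ring B aryloxy)propane-1,3-diol carrying the three silyl ethers and the ring D bromide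
Conditions: LiBH4 (4 equiv), MeOH (4 equiv), THF, 0 °C → rt; aq. NH4Cl
Reagents that add atoms: none
Why: Hydride reduction; reductive removal of the auxiliary and cleavage of the aryl acetate should give the erythro diol and the free ring A phenol while the silyl ethers stay.

Step 18
Reactants: 30 aryl bromide
Product: 32 (E)-enal with three silyl ethers, via diethyl acetal 31 (not isolated)
Conditions: CH2=CHCH(OEt)2 (3 equiv), Pd(OAc)2 (5 mol %), n-Bu4NOAc (2 equiv), K2CO3 (2.5 equiv), KCl (1 equiv), DMF, 90 °C; then 1 M HCl, THF, 0 °C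
Reagents that add atoms: acrolein diethyl acetal, C=CC(OCC)OCC; water, O
Why: Mizoroki–Heck reaction with acrolein diethyl acetal under phosphine-free acetate conditions; syn insertion and β-hydride elimination towards the ring should give the E-cinnamyl acetal, which cold dilute acid hydrolyses to the enal.

Step 19
Reactants: 32 (E)-enal with three silyl ethers
Product: 33 target compound CNP0192639.1
Conditions: HF·pyridine, pyridine, THF, 0 °C → rt
Reagents that add atoms: none
Why: Fluoride desilylation under buffered conditions; the enal, the benzylic alcohols and the aryl ethers should survive, and no stereocentre is exposed to base or strong acid.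

**Compound list**

1 | 2'-hydroxy-3'-methoxyacetophenone | CC(=O)c1cccc(OC)c1O | starting material
2 | 5'-bromo-2'-hydroxy-3'-methoxyacetophenone | CC(=O)c1cc(Br)cc(OC)c1O | intermediate
3 | (E)-1-(5-bromo-2-hydroxy-3-methoxyphenyl)-3-(dimethylamino)prop-2-en-1-one (not isolated) | CN(C)/C=C/C(=O)c1cc(Br)cc(OC)c1O | intermediate
4 | 6-bromo-8-methoxy-4H-chromen-4-one | COc1cc(Br)cc2c1OC=CC2=O | intermediate
5 | 4-bromo-2,6-dimethoxyphenol | COc1cc(Br)cc(OC)c1O | starting material
6 | 2-(benzyloxy)-5-bromo-1,3-dimethoxybenzene | COc1cc(Br)cc(OC)c1OCc1ccccc1 | intermediate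
7 | (4-benzyloxy-3,5-dimethoxyphenyl)lithium (not isolated) | [Li]c1cc(OC)c(OCc2ccccc2)c(OC)c1 | intermediate
8 | lithium (4-benzyloxy-3,5-dimethoxyphenyl)triisopropoxyborate (not isolated) | [Li+].COc1cc([B-](OC(C)C)(OC(C)C)OC(C)C)cc(OC)c1OCc1ccccc1 | intermediate
9 | (4-benzyloxy-3,5-dimethoxyphenyl)boronic acid | COc1cc(B(O)O)cc(OC)c1OCc1ccccc1 | intermediate
10 | (2R)-2-(4-benzyloxy-3,5-dimethoxyphenyl)-6-bromo-8-methoxychroman-4-one | COc1cc([C@@H]2Oc3c(OC)cc(Br)cc3C(=O)C2)cc(OC)c1OCc1ccccc1 | intermediate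
11 | (2R)-2-(4-benzyloxy-3,5-dimethoxyphenyl)-6-bromo-4,8-dimethoxy-2H-chromene (not isolated) | COc1cc([C@@H]2Oc3c(OC)cc(Br)cc3C(OC)=C2)cc(OC)c1OCc1ccccc1 | intermediate
12 | (2S,3S)-3-[acetoxy(phenyl)-λ3-iodanyl]-2-(4-benzyloxy-3,5-dimethoxyphenyl)-6-bromo-4,4,8-trimethoxychromane, iodane trans to the aryl group (not isolated) | COc1cc([C@@H]2Oc3c(OC)cc(Br)cc3C(OC)(OC)[C@H]2I(OC(C)=O)c2ccccc2)cc(OC)c1OCc1ccccc1 | intermediate
13 | methyl (2R,3R)-2-(4-benzyloxy-3,5-dimethoxyphenyl)-5-bromo-7-methoxy-2,3-dihydrobenzofuran-3-carboxylate (trans) | COc1cc([C@@H]2Oc3c(OC)cc(Br)cc3[C@H]2C(=O)OC)cc(OC)c1OCc1ccccc1 | intermediate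
14 | methyl (2R,3R)-5-bromo-2-(4-hydroxy-3,5-dimethoxyphenyl)-7-methoxy-2,3-dihydrobenzofuran-3-carboxylate | COc1cc([C@@H]2Oc3c(OC)cc(Br)cc3[C@H]2C(=O)OC)cc(OC)c1O | intermediate
15 | (S)-4-benzyloxazolidin-2-one | O=C1OC[C@H](Cc2ccccc2)N1 | starting material
16 | lithium (S)-4-benzyl-2-oxooxazolidin-3-ide (not isolated) | [Li+].O=C1OC[C@H](Cc2ccccc2)[N-]1 | intermediate
17 | (S)-4-benzyl-3-(2-bromoacetyl)oxazolidin-2-one | O=C1OC[C@H](Cc2ccccc2)N1C(=O)CBr | intermediate
18 | methyl (2R,3R)-2-{4-[2-((S)-4-benzyl-2-oxooxazolidin-3-yl)-2-oxoethoxy]-3,5-dimethoxyphenyl}-5-bromo-7-methoxy-2,3-dihydrobenzofuran-3-carboxylate | COc1cc([C@@H]2Oc3c(OC)cc(Br)cc3[C@H]2C(=O)OC)cc(OC)c1OCC(=O)N1[C@@H](Cc2ccccc2)COC1=O | intermediate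
19 | syringaldehyde | COc1cc(C=O)cc(OC)c1O | starting material
20 | 4-formyl-2,6-dimethoxyphenyl acetate | COc1cc(C=O)cc(OC)c1OC(C)=O | intermediate
21 | trimethylsilyl ether of 22 at the new carbinol (not isolated) | CC(=O)Oc1c(OC)cc([C@@H](O[Si](C)(C)C)[C@@H](Oc2c(OC)cc([C@@H]3Oc4c(OC)cc(Br)cc4[C@H]3C(=O)OC)cc2OC)C(=O)N2[C@@H](Cc3ccccc3)COC2=O)cc1OC | intermediate
22 | methyl (2R,3R)-2-{4-[(1R,2R)-1-(4-acetoxy-3,5-dimethoxyphenyl)-3-((S)-4-benzyl-2-oxooxazolidin-3-yl)-1-hydroxy-3-oxopropan-2-yl]oxy-3,5-dimethoxyphenyl}-5-bromo-7-methoxy-2,3-dihydrobenzofuran-3-carboxylate (anti adduct) | CC(=O)Oc1c(OC)cc([C@@H](O)[C@@H](Oc2c(OC)cc([C@@H]3Oc4c(OC)cc(Br)cc4[C@H]3C(=O)OC)cc2OC)C(=O)N2[C@@H](Cc3ccccc3)COC2=O)cc1OC | intermediate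
23 | (1R,2S)-2-{4-[(2R,3S)-5-bromo-3-(hydroxymethyl)-7-methoxy-2,3-dihydrobenzofuran-2-yl]-2,6-dimethoxyphenoxy}-1-(4-hydroxy-3,5-dimethoxyphenyl)propane-1,3-diol | COc1cc([C@@H](O)[C@H](CO)Oc2c(OC)cc([C@@H]3Oc4c(OC)cc(Br)cc4[C@H]3CO)cc2OC)cc(OC)c1O | intermediate
24 | (S)-4-benzyl-3-{2-[4-((1R,2S)-2-{4-[(2R,3S)-5-bromo-3-(hydroxymethyl)-7-methoxy-2,3-dihydrobenzofuran-2-yl]-2,6-dimethoxyphenoxy}-1,3-dihydroxypropyl)-2,6-dimethoxyphenoxy]acetyl}oxazolidin-2-one | COc1cc([C@@H](O)[C@H](CO)Oc2c(OC)cc([C@@H]3Oc4c(OC)cc(Br)cc4[C@H]3CO)cc2OC)cc(OC)c1OCC(=O)N1[C@@H](Cc2ccccc2)COC1=O | intermediate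
25 | tris(tert-butyldimethylsilyl) ether of 24 (C3 hydroxymethyl group, O7 and O9 of the ring B chain) | COc1cc([C@@H](O[Si](C)(C)C(C)(C)C)[C@H](CO[Si](C)(C)C(C)(C)C)Oc2c(OC)cc([C@@H]3Oc4c(OC)cc(Br)cc4[C@H]3CO[Si](C)(C)C(C)(C)C)cc2OC)cc(OC)c1OCC(=O)N1[C@@H](Cc2ccccc2)COC1=O | intermediate
26 | vanillin | COc1cc(C=O)ccc1O | starting material
27 | 4-formyl-2-methoxyphenyl acetate | COc1cc(C=O)ccc1OC(C)=O | intermediate
28 | trimethylsilyl ether of 29 at the new carbinol (not isolated) | CC(=O)Oc1ccc([C@@H](O[Si](C)(C)C)[C@@H](Oc2c(OC)cc([C@@H](O[Si](C)(C)C(C)(C)C)[C@H](CO[Si](C)(C)C(C)(C)C)Oc3c(OC)cc([C@@H]4Oc5c(OC)cc(Br)cc5[C@H]4CO[Si](C)(C)C(C)(C)C)cc3OC)cc2OC)C(=O)N2[C@@H](Cc3ccccc3)COC2=O)cc1OC | intermediate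
29 | (S)-4-benzyl-3-[(2R,3R)-3-(4-acetoxy-3-methoxyphenyl)-3-hydroxy-2-(ring B aryloxy)propanoyl]oxazolidin-2-one, ring B aryloxy = the tris-silylated phenoxy residue of 25 (anti adduct) | CC(=O)Oc1ccc([C@@H](O)[C@@H](Oc2c(OC)cc([C@@H](O[Si](C)(C)C(C)(C)C)[C@H](CO[Si](C)(C)C(C)(C)C)Oc3c(OC)cc([C@@H]4Oc5c(OC)cc(Br)cc5[C@H]4CO[Si](C)(C)C(C)(C)C)cc3OC)cc2OC)C(=O)N2[C@@H](Cc3ccccc3)COC2=O)cc1OC | intermediate
30 | (1R,2S)-1-(4-hydroxy-3-methoxyphenyl)-2-(ring B aryloxy)propane-1,3-diol with three silyl ethers and the ring D bromide | COc1cc([C@@H](O)[C@H](CO)Oc2c(OC)cc([C@@H](O[Si](C)(C)C(C)(C)C)[C@H](CO[Si](C)(C)C(C)(C)C)Oc3c(OC)cc([C@@H]4Oc5c(OC)cc(Br)cc5[C@H]4CO[Si](C)(C)C(C)(C)C)cc3OC)cc2OC)ccc1O | intermediate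
31 | (E)-3,3-diethoxyprop-1-enyl analogue of 30, bromine replaced (not isolated) | COc1cc([C@@H](O)[C@H](CO)Oc2c(OC)cc([C@@H](O[Si](C)(C)C(C)(C)C)[C@H](CO[Si](C)(C)C(C)(C)C)Oc3c(OC)cc([C@@H]4Oc5c(OC)cc(/C=C/C(OCC)OCC)cc5[C@H]4CO[Si](C)(C)C(C)(C)C)cc3OC)cc2OC)ccc1O | intermediate
32 | tris(tert-butyldimethylsilyl) ether of the target (C3 hydroxymethyl group, O7 and O9 of the ring B chain) | COc1cc([C@@H](O)[C@H](CO)Oc2c(OC)cc([C@@H](O[Si](C)(C)C(C)(C)C)[C@H](CO[Si](C)(C)C(C)(C)C)Oc3c(OC)cc([C@@H]4Oc5c(OC)cc(/C=C/C=O)cc5[C@H]4CO[Si](C)(C)C(C)(C)C)cc3OC)cc2OC)ccc1O | intermediate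
33 | (E)-3-{(2R,3S)-2-[4-((1R,2S)-1,3-dihydroxy-1-{4-[(1R,2S)-1,3-dihydroxy-1-(4-hydroxy-3-methoxyphenyl)propan-2-yloxy]-3,5-dimethoxyphenyl}propan-2-yloxy)-3,5-dimethoxyphenyl]-3-(hydroxymethyl)-7-methoxy-2,3-dihydrobenzofuran-5-yl}acrylaldehyde | COc1cc([C@@H](O)[C@H](CO)Oc2c(OC)cc([C@@H](O)[C@H](CO)Oc3c(OC)cc([C@@H]4Oc5c(OC)cc(/C=C/C=O)cc5[C@H]4CO)cc3OC)cc2OC)ccc1O | target

**Step count and risks**

Total: 19 steps. Longest linear sequence: 14 steps (1, 2, 5, 6, 7, 9, 11, 12, 13, 14, 16, 17, 18, 19).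

Steps most likely to fail:

Step 6 (ring contraction). Migration of the ring D carbon may lose to dehydrogenation to the flavone or to shift of the electron-rich C2 aryl group. Acid may also open the C2–O bond and erode the C2 configuration, and the iodane may attack ring C. Fallback from 10, returning at 13: the same C3–C3a bond is made through a carbene instead of an iodonium ion. The lithium enolate of 10 [LiN(SiMe3)2, THF, −78 °C] is acylated with CF3CO2CH2CF3 to the 3-trifluoroacetyl flavanone (enol form) F1. Deacylative diazo transfer (MsN3, Et3N, aqueous MeCN) gives the 3-diazoflavanone F2. Irradiation in MeOH triggers a Wolff rearrangement, favoured by the locked s-cis diazoketone, to the ring-contracted ketene F3. Methanol traps F3 as the trans ester 13 mixed with the cis ester F4, and NaOMe in MeOH equilibrates the mixture to 13.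

Step 11 (anti-aldol; step 16 shares the risk). Magnesium may be bound by the aryloxy oxygen and its flanking methoxy groups, which could erode the anti or the facial selectivity. Addition to the electron-rich aldehyde may be slow, and the adduct may revert by retro-aldol. Fallback from 14, returning at 23: C8 is set by a boron syn-aldol and C7 is then inverted. (R)-4-Benzyloxazolidin-2-one is lithiated to lithium (R)-4-benzyl-2-oxooxazolidin-3-ide F5 and acylated as in step 8 to (R)-4-benzyl-3-(2-bromoacetyl)oxazolidin-2-one F6. F6 alkylates 14 (K2CO3, acetone) to the (R)-imide F7. The Bu2BOTf/i-Pr2NEt syn-aldol with 20 gives the (2R,3S) syn adduct F8. Mitsunobu inversion of the carbinol (4-nitrobenzoic acid, PPh3, DIAD) gives the (2R,3R) 4-nitrobenzoate F9. LiBH4 then removes the auxiliary, the benzoate, the acetate and the C3 ester to give 23.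

Step 18 (Heck). Oxidative addition to the electron-rich aryl bromide may be slow, β-hydride elimination may run towards the acetal carbon and give the propanoate, and the phenolic aryl glycerol ether may degrade under base at 90 °C. Fallback from 30, returning at 31 and then 32: a Suzuki–Miyaura coupling with (E)-2-(3,3-diethoxyprop-1-en-1-yl)-4,4,5,5-tetramethyl-1,3,2-dioxaborolane (Pd(OAc)2, SPhos, K3PO4, THF/H2O, 50 °C). It gives the same acetal 31 at lower temperature, with the position and geometry of the double bond fixed by the reagent; hydrolysis as in step 18 gives 32. No new compound arises (F0).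

**Further compounds**

F1 | step 6 | (2S)-2-(4-benzyloxy-3,5-dimethoxyphenyl)-6-bromo-4-hydroxy-8-methoxy-3-(trifluoroacetyl)-2H-chromene (enol form of the 3-trifluoroacetyl flavanone) | COc1cc([C@@H]2Oc3c(OC)cc(Br)cc3C(O)=C2C(=O)C(F)(F)F)cc(OC)c1OCc1ccccc1
F2 | step 6 | (2S)-2-(4-benzyloxy-3,5-dimethoxyphenyl)-6-bromo-3-diazo-8-methoxychroman-4-one | COc1cc([C@@H]2Oc3c(OC)cc(Br)cc3C(=O)C2=[N+]=[N-])cc(OC)c1OCc1ccccc1
F3 | step 6 | (2S)-2-(4-benzyloxy-3,5-dimethoxyphenyl)-5-bromo-7-methoxy-3-(oxomethylidene)-2,3-dihydrobenzofuran (ketene) | COc1cc([C@@H]2Oc3c(OC)cc(Br)cc3C2=C=O)cc(OC)c1OCc1ccccc1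
F4 | step 6 | methyl (2R,3S)-2-(4-benzyloxy-3,5-dimethoxyphenyl)-5-bromo-7-methoxy-2,3-dihydrobenzofuran-3-carboxylate (cis) | COc1cc([C@@H]2Oc3c(OC)cc(Br)cc3[C@@H]2C(=O)OC)cc(OC)c1OCc1ccccc1
F5 | step 11 | lithium (R)-4-benzyl-2-oxooxazolidin-3-ide | [Li+].O=C1OC[C@@H](Cc2ccccc2)[N-]1
F6 | step 11 | (R)-4-benzyl-3-(2-bromoacetyl)oxazolidin-2-one | O=C1OC[C@@H](Cc2ccccc2)N1C(=O)CBr
F7 | step 11 | methyl (2R,3R)-2-{4-[2-((R)-4-benzyl-2-oxooxazolidin-3-yl)-2-oxoethoxy]-3,5-dimethoxyphenyl}-5-bromo-7-methoxy-2,3-dihydrobenzofuran-3-carboxylate | COc1cc([C@@H]2Oc3c(OC)cc(Br)cc3[C@H]2C(=O)OC)cc(OC)c1OCC(=O)N1[C@H](Cc2ccccc2)COC1=O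
F8 | step 11 | (2R,3S) syn-aldol adduct of F7 with 20 [(1S,2R) in the propan-2-yloxy numbering of 22] | CC(=O)Oc1c(OC)cc([C@H](O)[C@@H](Oc2c(OC)cc([C@@H]3Oc4c(OC)cc(Br)cc4[C@H]3C(=O)OC)cc2OC)C(=O)N2[C@H](Cc3ccccc3)COC2=O)cc1OC
F9 | step 11 | (2R,3R) 4-nitrobenzoate from F8 with inverted carbinol carbon | CC(=O)Oc1c(OC)cc([C@@H](OC(=O)c2ccc(cc2)[N+](=O)[O-])[C@@H](Oc2c(OC)cc([C@@H]3Oc4c(OC)cc(Br)cc4[C@H]3C(=O)OC)cc2OC)C(=O)N2[C@H](Cc3ccccc3)COC2=O)cc1OC
F0 | step 18 | none | none
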